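**Retrosynthetic overview**
- The only strategic bond is the ester alkyl C–O bond (ArCO2–CH2R).
- Cutting it gives 2,3-dihydroxybenzoic acid and heneicosan-1-ol, both purchasable.
- No ring is formed: the benzene ring comes intact from the acid.
- No protecting groups are planned: the CO2H is esterified chemoselectively in the presence of the free catechol.

Assumption: the target has no stereocentre (it is achiral), so "single enantiomer" requires no stereocontrol; the chain in the SMILES is C21 (heneicosyl).

**Step 1**
Reactants: 1 2,3-dihydroxybenzoic acid (1.2 equiv); 2 heneicosan-1-ol (1.0 equiv, limiting)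
Product: 3 heneicosyl 2,3-dihydroxybenzoate (gentiside I)
Conditions: PPh3 (1.2 equiv), DIAD (1.2 equiv, added dropwise), dry THF, 0 °C → rt, 16 h, N2
Reagents that add atoms: none
Why: Chemoselective Mitsunobu esterification — the carboxylic acid (pKa about 3) is far more acidic than either phenol (pKa about 10 or higher), so only its carboxylate displaces the PPh3-activated primary hydroxyl by SN2, and with the alcohol limiting nothing remains to etherify the catechol; no stereocentre is created.

**Compound list**
1 | 2,3-dihydroxybenzoic acid | OC(=O)c1cccc(O)c1O | starting material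
2 | heneicosan-1-ol (1-heneicosanol) | CCCCCCCCCCCCCCCCCCCCCO | starting material
3 | heneicosyl 2,3-dihydroxybenzoate (gentiside I) | CCCCCCCCCCCCCCCCCCCCCOC(=O)c1cccc(O)c1O | target

**Total step count:** 1
**Longest linear sequence:** 1 step

**Steps most likely to fail**
The route has a single step, so only step 1 can be ranked.

Step 1 could fail in three ways:
- partial O-alkylation of the 3-OH phenol;
- poor conversion, because the waxy C21 alcohol is sparingly soluble in cold THF;
- co-elution of the lipophilic product with the phosphine- and azo-derived residues.

Fallback for step 1: this changes the approach from alkyl C–O bond formation on the unprotected catechol to acyl C–O bond formation on a protected catechol. It sets out from 1 and comes back to the route at 3. Compound 1 is perbenzylated (BnBr 3.5 equiv, K2CO3, DMF, 60 °C) to benzyl 2,3-bis(benzyloxy)benzoate F1. Saponification (NaOH, MeOH/THF/H2O, reflux, then HCl) gives 2,3-bis(benzyloxy)benzoic acid F2. Steglich coupling of this acid with 2 (EDC·HCl, cat. DMAP, CH2Cl2, rt) gives heneicosyl 2,3-bis(benzyloxy)benzoate F3. Hydrogenolysis (H2 1 atm, 10% Pd/C, EtOAc/THF, rt) then removes both benzyl ethers, leaves the alkyl ester untouched, and delivers 3.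

**Further compounds**
F1 | step 1 | benzyl 2,3-bis(benzyloxy)benzoate | O=C(OCc1ccccc1)c1cccc(OCc2ccccc2)c1OCc1ccccc1
F2 | step 1 | 2,3-bis(benzyloxy)benzoic acid | OC(=O)c1cccc(OCc2ccccc2)c1OCc1ccccc1
F3 | step 1 | heneicosyl 2,3-bis(benzyloxy)benzoate | CCCCCCCCCCCCCCCCCCCCCOC(=O)c1cccc(OCc2ccccc2)c1OCc1ccccc1
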